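**Strategy.** In drimane numbering, ring A is disconnected across C3–C4 and C5–C10 as a [4+2]. C4=C5 is the alkene of a mesityl-oxide-type enone whose carbonyl is C6, and C10(CH3)=C1–C2=C3 is a diene carried by C9. Because C6 and C9 are joined through C7–C8, one intramolecular Diels–Alder reaction of an open-chain trienone closes rings A and B together and creates the quaternary C4 and C10. The precursor is a 2,3-disubstituted succinate (C12 on C8, C11 on C9) assembled by one catalytic Michael addition. Its two stereocentres relay to C10 in the cycloaddition; C5, C8 and C6 are then set from C10 by equilibration, hydrogenation and hydride delivery.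

Key step: step 6

Remark: atoms are named by drimane numbering (ring A = C1–C5, C10; ring B = C5–C10; C11 on C9, C12 on C8).
Remark: the quinine-derived squaramide in step 5 is assumed, by analogy with related N-acylpyrazole additions, to give the (2S,3S) adduct; the quinidine-derived pseudo-enantiomer gives the antipode.

Step 1
Reactants: 1 but-3-yn-1-ol
Product: 3 (3E)-3-methylhexa-3,5-dien-1-ol, via alkenylalane 2 (not isolated)
Conditions: Me3Al (3 equiv), Cp2ZrCl2 (0.25 equiv), CH2Cl2, 0 °C to rt; then CH2=CHBr (1.5 equiv), ZnCl2 (1 equiv), Pd(PPh3)4 (3 mol %), THF, rt; 1 M HCl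
Reagents that add atoms: trimethylaluminium, C[Al](C)C; vinyl bromide, C=CBr
Why: Zirconium-catalysed syn-carboalumination places CH3 and Al cis on the alkyne, and the Negishi coupling of the alkenyl metal with vinyl bromide goes with retention, so the trisubstituted alkene should form E (chain trans to vinyl), as the cycloaddition needs.

Step 2
Reactants: 3 (3E)-3-methylhexa-3,5-dien-1-ol
Product: 4 (3E)-3-methylhexa-3,5-dienoic acid
Conditions: TEMPO (0.2 equiv), PhI(OAc)2 (2.2 equiv), MeCN/H2O (1:1), 0 °C to rt
Reagents that add atoms: water, O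
Why: Oxoammonium (TEMPO) oxidation takes the primary alcohol through the aldehyde hydrate to the acid without base, so the β,γ-unsaturated diene should not move into conjugation; no stereocentre is involved.

Step 3
Reactants: 4 (3E)-3-methylhexa-3,5-dienoic acid
Product: 5 1-[(3E)-3-methylhexa-3,5-dienoyl]-3,5-dimethyl-1H-pyrazole
Conditions: 3,5-dimethylpyrazole (1.1 equiv), DCC (1.1 equiv), CH2Cl2, 0 °C
Reagents that add atoms: 3,5-dimethyl-1H-pyrazole, Cc1cc(C)[nH]n1
Why: Carbodiimide N-acylation gives an activated amide whose α-CH2 is acidic enough for amine catalysis; no base is present, so the diene stays β,γ.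

Step 4
Reactants: 6 (2E)-4-tert-butoxy-4-oxobut-2-enoic acid (fumaric acid mono-tert-butyl ester)
Product: 8 tert-butyl (2E)-6-methyl-4-oxohepta-2,5-dienoate, via acid chloride 7 (not isolated)
Conditions: Me2C=C(Cl)NMe2 (1.1 equiv), CH2Cl2, 0 °C; then Me2C=CHMgBr (1.05 equiv), Fe(acac)3 (3 mol %), THF, −78 °C
Reagents that add atoms: 2-methylprop-1-enylmagnesium bromide, CC(C)=C[Mg]Br
Why: Neutral acid chloride formation spares the tert-butyl ester, and iron-catalysed acylation of the alkenyl Grignard reagent at −78 °C outruns conjugate or second addition, so the cross-conjugated dienone should keep the E fumarate alkene.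

Step 5
Reactants: 5 1-[(3E)-3-methylhexa-3,5-dienoyl]-3,5-dimethyl-1H-pyrazole; 8 tert-butyl (2E)-6-methyl-4-oxohepta-2,5-dienoate
Product: 9 tert-butyl (2S,3S)-4-(3,5-dimethyl-1H-pyrazol-1-yl)-2-(4-methyl-2-oxopent-3-en-1-yl)-4-oxo-3-[(2E)-penta-2,4-dien-2-yl]butanoate
Conditions: 3-{[3,5-bis(trifluoromethyl)phenyl]amino}-4-{[(8α,9S)-6′-methoxycinchonan-9-yl]amino}cyclobut-3-ene-1,2-dione (quinine-derived squaramide, 10 mol %), CH2Cl2, 0 °C
Reagents that add atoms: none
Why: Bifunctional amine–squaramide Michael addition: the quinuclidine deprotonates the α-CH2 of the N-acylpyrazole, the squaramide binds the γ-oxo-enoate, and bond formation at the enoate carbon β to the ketone inside this ion pair should set C9 and C8 together (anti, 2S,3S) under catalyst control.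

Step 6
Reactants: 9 tert-butyl (2S,3S)-4-(3,5-dimethyl-1H-pyrazol-1-yl)-2-(4-methyl-2-oxopent-3-en-1-yl)-4-oxo-3-[(2E)-penta-2,4-dien-2-yl]butanoate
Product: 10 tert-butyl (1S,2S,4aR,8aS)-1-[(3,5-dimethyl-1H-pyrazol-1-yl)carbonyl]-5,5,8a-trimethyl-4-oxo-1,2,3,4,4a,5,6,8a-octahydronaphthalene-2-carboxylate
Conditions: Me2AlCl (2.2 equiv), CH2Cl2, −78 to −20 °C; 1 M HCl
Reagents that add atoms: none
Why: Type 1 intramolecular Diels–Alder reaction (IMDA) of a 1,7,9-decatrien-3-one under Me2AlCl activation (one equivalent is held by the N-acylpyrazole, the second complexes the C6 ketone): the enone C4=C5 adds to the s-cis diene C10=C1–C2=C3 in a concerted, asynchronous [4+2] in which the peripheral C3–C4 bond (unhindered diene CH2 to the enone β-carbon, positive charge building at tertiary C10) leads and C5–C10 follows. Ring A closes as the new cyclohexene by both bonds and ring B closes by the C5–C10 bond alone over the four-atom tether C6–C7–C8–C9, so both quaternary carbons arise in one event and neither new bond joins two fully substituted carbons. The step needs endo selectivity (C6 carbonyl under the diene, chair-like tether), the usual course of Lewis-acid-promoted decatrienone cyclisations; it is reinforced here because in this mode the inside C10 methyl is gauche to H5 instead of C6 and the C9–C8 bond does not eclipse that methyl. In the endo chair the C8 tert-butyl ester is equatorial and therefore 1,3-cis to the C10 methyl, which selects the diene face and should make C10 S relative to (8S,9S); the C9 acyl group, next to the fully substituted C10, has no equatorial preference and takes the axial site that its anti relation to C8 imposes, the other chair placing the C8 ester 1,3-diaxial to diene carbon C1. C5 is formed cis to the C10 methyl (5β-H) by the endo topography, and this kinetic ring fusion is accepted and corrected in step 8. The closest known reaction type is the Lewis-acid-catalysed IMDA of 1,7,9-decatrien-3-ones to cis-octalones with equatorial tether substituents.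

Step 7
Reactants: 10 tert-butyl (1S,2S,4aR,8aS)-1-[(3,5-dimethyl-1H-pyrazol-1-yl)carbonyl]-5,5,8a-trimethyl-4-oxo-1,2,3,4,4a,5,6,8a-octahydronaphthalene-2-carboxylate
Product: 11 (1S,2S,4aR,8aS)-2-(tert-butoxycarbonyl)-5,5,8a-trimethyl-4-oxo-1,2,3,4,4a,5,6,8a-octahydronaphthalene-1-carboxylic acid
Conditions: LiOH (3 equiv), THF/H2O (3:1), 0 °C; 1 M HCl to pH 3
Reagents that add atoms: lithium hydroxide, [Li+].[OH-]
Why: The N-acylpyrazole is an activated amide that hydroxide cleaves by addition–elimination far faster than the tert-butyl ester; the carboxylate formed shields H9 from exchange, and any drift at C5 is harmless because C5 is reset in step 8.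

Step 8
Reactants: 11 (1S,2S,4aR,8aS)-2-(tert-butoxycarbonyl)-5,5,8a-trimethyl-4-oxo-1,2,3,4,4a,5,6,8a-octahydronaphthalene-1-carboxylic acid
Product: 13 (1R,4aS,8aS)-2-(tert-butoxycarbonyl)-5,5,8a-trimethyl-4-oxo-1,4,4a,5,6,8a-hexahydronaphthalene-1-carboxylic acid, via cis-fused enone 12 (not isolated)
Conditions: IBX (2.2 equiv), DMSO, 70 °C; then DBU (4 equiv), 40 °C; 1 M HCl
Reagents that add atoms: none
Why: IBX dehydrogenation can only run towards C7–C8 because C4 and C10 carry no hydrogen; with C8 trigonal nothing is syn-axial to the C10 methyl, so DBU should equilibrate C5 through the cross-conjugated dienolate to the trans-fused 7-en-6-one (also the product of protonation anti to the C10 methyl), while the C9 carboxylate makes γ-deprotonation at C9 a dianion formation and keeps C9 fixed (its descriptor changes to R only because C8 gains priority).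

Step 9
Reactants: 13 (1R,4aS,8aS)-2-(tert-butoxycarbonyl)-5,5,8a-trimethyl-4-oxo-1,4,4a,5,6,8a-hexahydronaphthalene-1-carboxylic acid
Product: 14 (1S,2S,4aS,8aS)-2-(tert-butoxycarbonyl)-5,5,8a-trimethyl-4-oxodecahydronaphthalene-1-carboxylic acid
Conditions: H2 (1 atm), 10% Pd/C, EtOAc, rt
Reagents that add atoms: none
Why: Heterogeneous hydrogenation saturates C1=C2 and the enoate C7=C8; hydrogen should reach C8 from the α face, opposite the axial C10 methyl and beside the small axial H9, leaving the C12 ester β (axial, cis to C11) under kinetic control.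

Step 10
Reactants: 15 (2E,4E,6E)-octa-2,4,6-trienoic acid
Product: 16 (2E,4E,6E)-octa-2,4,6-trienoyl chloride
Conditions: (COCl)2 (1.2 equiv), DMF (cat.), CH2Cl2, 0 °C to rt; evaporation
Reagents that add atoms: oxalyl chloride, ClC(=O)C(=O)Cl
Why: Chloroiminium-catalysed conversion of the acid into its chloride is mild enough to leave the all-E triene untouched.

Step 11
Reactants: 14 (1S,2S,4aS,8aS)-2-(tert-butoxycarbonyl)-5,5,8a-trimethyl-4-oxodecahydronaphthalene-1-carboxylic acid; 16 (2E,4E,6E)-octa-2,4,6-trienoyl chloride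
Product: 18 (1S,2S,4R,4aS,8aS)-2-(tert-butoxycarbonyl)-5,5,8a-trimethyl-4-{[(2E,4E,6E)-octa-2,4,6-trienoyl]oxy}decahydronaphthalene-1-carboxylic acid, via dilithium alkoxide 17 (not isolated)
Conditions: LiBH(s-Bu)3 (2.3 equiv), THF, −78 °C; then 16 (1.3 equiv), DMAP (0.2 equiv), −78 to 0 °C; sat. NaHCO3, then 1 M HCl to pH 3
Reagents that add atoms: none
Why: Hydride reduction and O-acylation in one flask: after the first equivalent deprotonates the acid, the bulky borohydride should attack the C6 ketone from the equatorial α face because the β face carries three axial groups (C10 methyl, 4β-methyl, C12 ester), and the axial 6β-alkoxide (6R) is acylated at once, before it can lactonise onto the syn-axial C12 ester.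

Step 12
Reactants: 18 (1S,2S,4R,4aS,8aS)-2-(tert-butoxycarbonyl)-5,5,8a-trimethyl-4-{[(2E,4E,6E)-octa-2,4,6-trienoyl]oxy}decahydronaphthalene-1-carboxylic acid
Product: 19 (1S,2S,4R,4aS,8aS)-5,5,8a-trimethyl-4-{[(2E,4E,6E)-octa-2,4,6-trienoyl]oxy}decahydronaphthalene-1,2-dicarboxylic acid
Conditions: CF3CO2H/CH2Cl2 (1:4), 0 °C
Reagents that add atoms: none
Why: Acidolysis of the tert-butyl ester (loss of 2-methylpropene) frees the C12 acid without hydrolysing the trienoate or enolising C8, so the axial 8β carboxyl should be kept.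

**Compound list**

1 | but-3-yn-1-ol | C#CCCO | starting material
2 | alkenylalane, (E)-Me2Al–CH=C(CH3)–CH2CH2–OAlMe2 | C[Al](C)OCC/C(C)=C/[Al](C)C | intermediate
3 | (3E)-3-methylhexa-3,5-dien-1-ol | OCC/C(C)=C/C=C | intermediate
4 | (3E)-3-methylhexa-3,5-dienoic acid | OC(=O)C/C(C)=C/C=C | intermediate
5 | 1-[(3E)-3-methylhexa-3,5-dienoyl]-3,5-dimethyl-1H-pyrazole | Cc1cc(C)n(n1)C(=O)C/C(C)=C/C=C | intermediate
6 | (2E)-4-tert-butoxy-4-oxobut-2-enoic acid | OC(=O)/C=C/C(=O)OC(C)(C)C | starting material
7 | tert-butyl (2E)-4-chloro-4-oxobut-2-enoate | ClC(=O)/C=C/C(=O)OC(C)(C)C | intermediate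
8 | tert-butyl (2E)-6-methyl-4-oxohepta-2,5-dienoate | CC(C)=CC(=O)/C=C/C(=O)OC(C)(C)C | intermediate
9 | tert-butyl (2S,3S)-4-(3,5-dimethyl-1H-pyrazol-1-yl)-2-(4-methyl-2-oxopent-3-en-1-yl)-4-oxo-3-[(2E)-penta-2,4-dien-2-yl]butanoate | CC(C)=CC(=O)C[C@H](C(=O)OC(C)(C)C)[C@H](C(=O)n1nc(C)cc1C)/C(C)=C/C=C | intermediate
10 | tert-butyl (1S,2S,4aR,8aS)-1-[(3,5-dimethyl-1H-pyrazol-1-yl)carbonyl]-5,5,8a-trimethyl-4-oxo-1,2,3,4,4a,5,6,8a-octahydronaphthalene-2-carboxylate (cis-fused) | O=C1C[C@H](C(=O)OC(C)(C)C)[C@H](C(=O)n3nc(C)cc3C)[C@@]2(C)C=CCC(C)(C)[C@@H]12 | intermediate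
11 | (1S,2S,4aR,8aS)-2-(tert-butoxycarbonyl)-5,5,8a-trimethyl-4-oxo-1,2,3,4,4a,5,6,8a-octahydronaphthalene-1-carboxylic acid (cis-fused) | O=C1C[C@H](C(=O)OC(C)(C)C)[C@H](C(=O)O)[C@@]2(C)C=CCC(C)(C)[C@@H]12 | intermediate
12 | (1R,4aR,8aS)-2-(tert-butoxycarbonyl)-5,5,8a-trimethyl-4-oxo-1,4,4a,5,6,8a-hexahydronaphthalene-1-carboxylic acid (cis-fused enone) | O=C1C=C(C(=O)OC(C)(C)C)[C@H](C(=O)O)[C@@]2(C)C=CCC(C)(C)[C@@H]12 | intermediate
13 | (1R,4aS,8aS)-2-(tert-butoxycarbonyl)-5,5,8a-trimethyl-4-oxo-1,4,4a,5,6,8a-hexahydronaphthalene-1-carboxylic acid (trans-fused enone) | O=C1C=C(C(=O)OC(C)(C)C)[C@H](C(=O)O)[C@@]2(C)C=CCC(C)(C)[C@H]12 | intermediate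
14 | (1S,2S,4aS,8aS)-2-(tert-butoxycarbonyl)-5,5,8a-trimethyl-4-oxodecahydronaphthalene-1-carboxylic acid | O=C1C[C@H](C(=O)OC(C)(C)C)[C@H](C(=O)O)[C@@]2(C)CCCC(C)(C)[C@H]12 | intermediate
15 | (2E,4E,6E)-octa-2,4,6-trienoic acid | C/C=C/C=C/C=C/C(=O)O | starting material
16 | (2E,4E,6E)-octa-2,4,6-trienoyl chloride | C/C=C/C=C/C=C/C(=O)Cl | intermediate
17 | dilithium (1S,2S,4R,4aS,8aS)-2-(tert-butoxycarbonyl)-5,5,8a-trimethyl-4-oxidodecahydronaphthalene-1-carboxylate | [Li+].[Li+].[O-][C@@H]1C[C@H](C(=O)OC(C)(C)C)[C@H](C(=O)[O-])[C@@]2(C)CCCC(C)(C)[C@H]12 | intermediate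
18 | (1S,2S,4R,4aS,8aS)-2-(tert-butoxycarbonyl)-5,5,8a-trimethyl-4-{[(2E,4E,6E)-octa-2,4,6-trienoyl]oxy}decahydronaphthalene-1-carboxylic acid | C/C=C/C=C/C=C/C(=O)O[C@@H]1C[C@H](C(=O)OC(C)(C)C)[C@H](C(=O)O)[C@@]2(C)CCCC(C)(C)[C@H]12 | intermediate
19 | (1S,2S,4R,4aS,8aS)-5,5,8a-trimethyl-4-{[(2E,4E,6E)-octa-2,4,6-trienoyl]oxy}decahydronaphthalene-1,2-dicarboxylic acid | C/C=C/C=C/C=C/C(=O)O[C@@H]1C[C@H](C(=O)O)[C@H](C(=O)O)[C@@]2(C)CCCC(C)(C)[C@H]12 | target

**Total step count:** 12. **Longest linear sequence:** 10 steps (1, 2, 3, 5, 6, 7, 8, 9, 11, 12).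

**Steps most likely to fail**

Step 6. The cycloaddition joins a diene terminus and a dienophile terminus that are both fully substituted. It may stall below the temperature at which the Lewis acid starts to cleave the tert-butyl ester or polymerise the diene, and leakage through the exo mode would appear as the C10 epimer. The fallback uses a cationic dienophile in place of a Lewis-acid-complexed one and sets out from 9. Silyl-triflate-catalysed ketalisation with 1,2-bis(trimethylsilyloxy)ethane (Me3SiOTf cat., CH2Cl2, −78 °C) should give the dioxolane ketal F1. On warming to −40 °C the same silyl triflate opens the ketal to a 2-alkenyl-1,3-dioxolan-2-ylium ion, a much stronger dienophile, whose intramolecular ionic Diels–Alder reaction and ring re-closure should give the ketal cycloadduct F2. Aqueous acid (TsOH, acetone/H2O) unmasks the ketone and the route is rejoined at 10.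

Step 5. Facial and diastereo-discrimination inside the ion pair may be low, the extended enolate may attack through its γ or ε carbon, and reversible deprotonation of the adduct may erode C9.

Step 8. The C5 equilibrium may be slow or may not lie far enough on the trans side, and prolonged base may move the C7=C8 bond out of conjugation. The fallback uses kinetic protonation instead of equilibration and sets out from 12, isolated after the IBX stage. LiN(i-Pr)2 (2.3 equiv, THF, −78 °C) should remove the acid proton and then H5, the only α-hydrogen of the enone, to give the dilithium dienolate F3. A quench with 2,6-di-tert-butyl-4-methylphenol should protonate C5 from the α face, anti to the C10 methyl, rejoining the route at 13.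

**Further compounds**

F1 | step 6 | tert-butyl (2S,3S)-4-(3,5-dimethyl-1H-pyrazol-1-yl)-2-{[2-(2-methylprop-1-en-1-yl)-1,3-dioxolan-2-yl]methyl}-4-oxo-3-[(2E)-penta-2,4-dien-2-yl]butanoate | CC(C)=CC1(OCCO1)C[C@H](C(=O)OC(C)(C)C)[C@H](C(=O)n2nc(C)cc2C)/C(C)=C/C=C
F2 | step 6 | spiro-1,3-dioxolane (ethylene) ketal at C6 of cycloadduct 10, configuration at C5, C8, C9 and C10 as in 10 | C1COC2(O1)C[C@H](C(=O)OC(C)(C)C)[C@H](C(=O)n4nc(C)cc4C)[C@@]3(C)C=CCC(C)(C)[C@@H]23
F3 | step 8 | dilithium cross-conjugated dienolate (C5=C6–O−, C7=C8) carboxylate of 12, configuration at C9 and C10 as in 12 | [Li+].[Li+].[O-]C1=C2C(C)(C)CC=C[C@]2(C)[C@@H](C(=O)[O-])C(C(=O)OC(C)(C)C)=C1
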